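**Retrosynthetic overview**
1. Lactol ring (formed last): open the O2–C3 bond to the δ-keto acid. Ring–chain closure is spontaneous, and C3 follows C4 under thermodynamic control.
2. α-Acyloxy ketone: cut the CH2–O bond to an (S)-diazoketone and unprotected 5-methylorsellinic acid (O–H insertion).
3. C4: the (S)-2-arylpropanoic acid comes from the arylacetic acid by enantioselective enediolate methylation. The arylacetic acid comes from lateral carboxylation of the 6-methyl group of a protected 5-methylorsellinate.
4. Both benzene rings (formed first, in one step): polyketide-type C2–C7 aldol aromatisation of a C-methylated 3,5,7-triketo ester made from benzyl acetoacetate and ethyl 2-methylacetoacetate.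
5. Ring order: benzene ring (one batch, split between the two halves), then the lactol ring.

Assumption: the presumed biosynthesis is taken as C2–C7 aldol aromatisation of C-methylated poly-β-keto chains for both arenes, spontaneous lactol closure of the δ-keto acid, and ester union with 5-methylorsellinic acid. The SMILES is read as (3R,4S), with 3-OH trans to 4-CH3.

**Route**

Step 1
Reactants: 1 benzyl acetoacetate; 2 ethyl 2-methylacetoacetate
Product: 4 benzyl 2,4-dihydroxy-5,6-dimethylbenzoate, via open-chain triketo ester 3 (not isolated)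
Conditions: 1, NaH, THF, 0 °C, then n-BuLi, 0 °C; add Na enolate of 2 (NaH, THF); 0 °C to reflux, 16 h; 2 M HCl
Reagents that add atoms: none
Why: Weiler-dianion γ-acylation (crossed Claisen) of 1 by the ester group of enolate-masked 2 gives the methylated tetraketide 3, whose most acidic C2 methylene adds to the C7 ketone and loses water (Harris-type biomimetic aldol aromatisation), the same reaction type as the known base-mediated self-condensation of acetoacetates to orsellinates, and no stereocentre survives.

Step 2
Reactants: 4 benzyl 2,4-dihydroxy-5,6-dimethylbenzoate (part of the batch)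
Product: 5 2,4-dihydroxy-5,6-dimethylbenzoic acid (5-methylorsellinic acid)
Conditions: H2 (1 atm), 10% Pd/C, EtOAc, rt
Reagents that add atoms: none
Why: Hydrogenolysis of the benzyl ester frees the hindered acid under neutral conditions and so avoids the hot alkali and the decarboxylation risk that saponification of a 2,6-disubstituted salicylate would bring.

Step 3
Reactants: 4 benzyl 2,4-dihydroxy-5,6-dimethylbenzoate
Product: 7 benzyl 2-(benzyloxy)-4-methoxy-5,6-dimethylbenzoate, via 4-O-methyl ether 6 (not isolated)
Conditions: K2CO3 (3 equiv), MeI (1.05 equiv), acetone, 40 °C; then BnBr (1.5 equiv), reflux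
Reagents that add atoms: iodomethane, CI; benzyl bromide, BrCc1ccccc1
Why: Williamson etherification under acidity control, in which the unchelated 4-OH para to the ester is deprotonated and methylated first while the 2-OH stays hydrogen-bonded to the ester carbonyl and is benzylated only afterwards at reflux.

Step 4
Reactants: 7 benzyl 2-(benzyloxy)-4-methoxy-5,6-dimethylbenzoate
Product: 8 2-[3-(benzyloxy)-2-(benzyloxycarbonyl)-5-methoxy-6-methylphenyl]acetic acid
Conditions: LiN(iPr)2 (2.2 equiv), THF, −78 °C; CO2 (g), −78 °C to rt; 1 M HCl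
Reagents that add atoms: carbon dioxide, O=C=O
Why: Lateral lithiation of an ortho-toluate, in which only the 6-methyl group is conjugated with the ester and therefore gives the ortho-quinodimethane-type dienolate, which CO2 traps at carbon to give the homophthalic half ester without creating a stereocentre.

Step 5
Reactants: 8 2-[3-(benzyloxy)-2-(benzyloxycarbonyl)-5-methoxy-6-methylphenyl]acetic acid
Product: 9 (2S)-2-[3-(benzyloxy)-2-(benzyloxycarbonyl)-5-methoxy-6-methylphenyl]propanoic acid
Conditions: N1,N3-bis[(1R)-1-phenyl-2-(piperidin-1-yl)ethyl]propane-1,3-diamine (1.05 equiv), n-BuLi (4.1 equiv), THF, −78 to 0 °C; MeI, −78 °C; 1 M HCl (amine recovered from the acid layer)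
Reagents that add atoms: iodomethane, CI
Why: Enantioselective alkylation of an arylacetic acid enediolate held in a mixed aggregate with a C2-symmetric chiral dilithium amide (traceless-auxiliary alkylation), in which the aggregate shields one enediolate face so that MeI sets the future C4 as (S), the sense I recall (not checked) for the (R,R)-amine with arylacetic acids and reversible with the equally available (S,S)-amine, while the doubly ortho-substituted benzoate should be too hindered to be attacked.

Step 6
Reactants: 9 (2S)-2-[3-(benzyloxy)-2-(benzyloxycarbonyl)-5-methoxy-6-methylphenyl]propanoic acid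
Product: 11 benzyl 2-(benzyloxy)-6-[(2S)-4-diazo-3-oxobutan-2-yl]-4-methoxy-5-methylbenzoate, via acid chloride 10 (not isolated)
Conditions: 1-chloro-N,N,2-trimethylprop-1-en-1-amine (1.1 equiv), CH2Cl2, 0 °C, 1 h; then CH2N2 (4 equiv), Et2O, 0 °C
Reagents that add atoms: diazomethane, C=[N+]=[N-]; 1-chloro-N,N,2-trimethylprop-1-en-1-amine, CC(C)=C(Cl)N(C)C (chlorine of 10 only)
Why: Neutral acid chloride formation with the α-chloroenamine followed by acylation of diazomethane (first half of the Arndt–Eistert sequence) adds the last carbon without any base, so neither ketene formation nor enolisation erodes the (S) centre.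

Step 7
Reactants: 11 benzyl 2-(benzyloxy)-6-[(2S)-4-diazo-3-oxobutan-2-yl]-4-methoxy-5-methylbenzoate; 5 2,4-dihydroxy-5,6-dimethylbenzoic acid
Product: 12 benzyl 2-(benzyloxy)-6-[(2S)-4-(2,4-dihydroxy-5,6-dimethylbenzoyloxy)-3-oxobutan-2-yl]-4-methoxy-5-methylbenzoate
Conditions: Rh2(OAc)4 (1 mol %), CH2Cl2/EtOAc, rt, slow addition of 11 to 5 (1.5 equiv)
Reagents that add atoms: none
Why: Rhodium-carbenoid O–H insertion, in which the electrophilic carbenoid is captured fastest by the most acidic O–H (the carboxyl group of 5), the hindered acid acts as nucleophile rather than acyl donor so its phenols need no protection, and the neutral medium leaves C4 untouched.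

Step 8
Reactants: 12 benzyl 2-(benzyloxy)-6-[(2S)-4-(2,4-dihydroxy-5,6-dimethylbenzoyloxy)-3-oxobutan-2-yl]-4-methoxy-5-methylbenzoate
Product: 14 [(3R,4S)-3,8-dihydroxy-6-methoxy-4,5-dimethyl-1-oxo-3,4-dihydro-1H-isochromen-3-yl]methyl 2,4-dihydroxy-5,6-dimethylbenzoate, via open δ-keto acid 13 (not isolated)
Conditions: H2 (1 atm), 10% Pd/C, EtOAc, rt; filter, concentrate below 30 °C
Reagents that add atoms: none
Why: Neutral hydrogenolysis frees the phenol and the benzoic acid without enolising C4, and the δ-keto acid 13 then closes by ring–chain tautomerism (the biosynthetic lactol closure), a reversible step that settles C3 in the isomer with the axial anomeric OH trans to the pseudoaxial 4-methyl group (which avoids the peri clash with the 5-methyl group), that is (3R,4S).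

**Compound list**
1 | benzyl acetoacetate | CC(=O)CC(=O)OCc1ccccc1 | starting material
2 | ethyl 2-methylacetoacetate (racemic) | CCOC(=O)C(C)C(C)=O | starting material
3 | benzyl 6-methyl-3,5,7-trioxooctanoate (racemic, enolised) | CC(=O)C(C)C(=O)CC(=O)CC(=O)OCc1ccccc1 | intermediate (not isolated)
4 | benzyl 2,4-dihydroxy-5,6-dimethylbenzoate | Cc1c(C)c(C(=O)OCc2ccccc2)c(O)cc1O | intermediate
5 | 2,4-dihydroxy-5,6-dimethylbenzoic acid | Cc1c(C)c(C(=O)O)c(O)cc1O | intermediate
6 | benzyl 2-hydroxy-4-methoxy-5,6-dimethylbenzoate | COc1cc(O)c(C(=O)OCc2ccccc2)c(C)c1C | intermediate (not isolated)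
7 | benzyl 2-(benzyloxy)-4-methoxy-5,6-dimethylbenzoate | COc1cc(OCc2ccccc2)c(C(=O)OCc2ccccc2)c(C)c1C | intermediate
8 | 2-[3-(benzyloxy)-2-(benzyloxycarbonyl)-5-methoxy-6-methylphenyl]acetic acid | COc1cc(OCc2ccccc2)c(C(=O)OCc2ccccc2)c(CC(=O)O)c1C | intermediate
9 | (2S)-2-[3-(benzyloxy)-2-(benzyloxycarbonyl)-5-methoxy-6-methylphenyl]propanoic acid | COc1cc(OCc2ccccc2)c(C(=O)OCc2ccccc2)c(c1C)[C@H](C)C(=O)O | intermediate
10 | (2S)-2-[3-(benzyloxy)-2-(benzyloxycarbonyl)-5-methoxy-6-methylphenyl]propanoyl chloride | COc1cc(OCc2ccccc2)c(C(=O)OCc2ccccc2)c(c1C)[C@H](C)C(=O)Cl | intermediate (not isolated)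
11 | benzyl 2-(benzyloxy)-6-[(2S)-4-diazo-3-oxobutan-2-yl]-4-methoxy-5-methylbenzoate | COc1cc(OCc2ccccc2)c(C(=O)OCc2ccccc2)c(c1C)[C@H](C)C(=O)C=[N+]=[N-] | intermediate
12 | benzyl 2-(benzyloxy)-6-[(2S)-4-(2,4-dihydroxy-5,6-dimethylbenzoyloxy)-3-oxobutan-2-yl]-4-methoxy-5-methylbenzoate | COc1cc(OCc2ccccc2)c(C(=O)OCc2ccccc2)c(c1C)[C@H](C)C(=O)COC(=O)c1c(O)cc(O)c(C)c1C | intermediate
13 | 2-[(2S)-4-(2,4-dihydroxy-5,6-dimethylbenzoyloxy)-3-oxobutan-2-yl]-6-hydroxy-4-methoxy-3-methylbenzoic acid | COc1cc(O)c(C(=O)O)c(c1C)[C@H](C)C(=O)COC(=O)c1c(O)cc(O)c(C)c1C | intermediate (not isolated)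
14 | [(3R,4S)-3,8-dihydroxy-6-methoxy-4,5-dimethyl-1-oxo-3,4-dihydro-1H-isochromen-3-yl]methyl 2,4-dihydroxy-5,6-dimethylbenzoate | COc1cc(O)c2c(c1C)[C@H](C)[C@](O)(COC(=O)c1c(O)cc(O)c(C)c1C)OC2=O | target

**Step count**
Total step count: 8. Longest linear sequence: 7 (steps 1, 3, 4, 5, 6, 7, 8).

**Steps most likely to fail**

First risk, step 1. Proton exchange between the dianion of 1 and the enolate of 2 can divert material to benzyl orsellinate, to pyrones, or to ester-exchanged products. The fallback sets out from 1 and builds the same chain one simple acyl unit at a time. The dianion of 1 is acylated with methyl propanoate to give benzyl 3,5-dioxoheptanoate F1. The trianion of F1 (LiN(iPr)2, 3.3 equiv, THF, 0 °C) is then acetylated at its terminal C6 carbanion with N-methoxy-N-methylacetamide. This comes back to the route at 3, which aromatises to 4 on the same acidic work-up.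

Second risk, step 5. The doubly ortho-substituted aryl group may disturb the mixed aggregate and lower the ee. The enediolate oxygen may also attack the neighbouring benzyl ester to give the homophthalic anhydride. The fallback sets out from 8 and separates bond formation from stereocontrol. Plain methylation (LiN(iPr)2, 2.2 equiv, then MeI) gives racemic 2-[3-(benzyloxy)-2-(benzyloxycarbonyl)-5-methoxy-6-methylphenyl]propanoic acid F2. This is kinetically resolved by asymmetric esterification with pivalic anhydride, iPr2NEt, (R)-benzotetramisole (5 mol %) and di(naphthalen-1-yl)methanol (0.5 equiv). As I recall, ortho-substituted 2-arylpropanoic acids respond especially well to this method, but I have not checked that. The (R)-acid is taken away as di(naphthalen-1-yl)methyl (2R)-2-[3-(benzyloxy)-2-(benzyloxycarbonyl)-5-methoxy-6-methylphenyl]propanoate F3. The unreacted (S)-acid is extracted with base, which comes back to the route at 9.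

Third risk, step 7. The phenolic O–H groups of 5, Wolff rearrangement, or intramolecular capture of the carbenoid by the neighbouring ester may compete with the carboxyl O–H. The fallback sets out from 11 and replaces carbenoid chemistry by an SN2 displacement. HBr (33% in AcOH, Et2O, 0 °C) converts 11 into benzyl 2-(benzyloxy)-6-[(2S)-4-bromo-3-oxobutan-2-yl]-4-methoxy-5-methylbenzoate F4. F4 is then alkylated by the carboxylate of 5, formed with only 1.0 equiv KHCO3 in DMF at 0 °C. Under these conditions the phenols stay protonated and C4 epimerisation is kept low. This comes back to the route at 12.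

**Further compounds**
F1 | step 1 | benzyl 3,5-dioxoheptanoate | CCC(=O)CC(=O)CC(=O)OCc1ccccc1
F2 | step 5 | racemic 2-[3-(benzyloxy)-2-(benzyloxycarbonyl)-5-methoxy-6-methylphenyl]propanoic acid | COc1cc(OCc2ccccc2)c(C(=O)OCc2ccccc2)c(c1C)C(C)C(=O)O
F3 | step 5 | di(naphthalen-1-yl)methyl (2R)-2-[3-(benzyloxy)-2-(benzyloxycarbonyl)-5-methoxy-6-methylphenyl]propanoate | COc1cc(OCc2ccccc2)c(C(=O)OCc2ccccc2)c(c1C)[C@@H](C)C(=O)OC(c1cccc2ccccc12)c1cccc2ccccc12
F4 | step 7 | benzyl 2-(benzyloxy)-6-[(2S)-4-bromo-3-oxobutan-2-yl]-4-methoxy-5-methylbenzoate | COc1cc(OCc2ccccc2)c(C(=O)OCc2ccccc2)c(c1C)[C@H](C)C(=O)CBr
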